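No portion of Q but the first can have had 5.0 h to react, since the feed lasts 80 min. Q is fed into G and gives L. Midnight and spring differ in their equivalents of G.

| setting | grey | teal | green | midnight | spring |
|---|---|---|---|---|---|
| Q | 0.050 M (fed, over 80 min) | 0.050 M (fed, over 80 min) | 0.050 M (fed, over 80 min) | 0.050 M (fed, over 80 min) | 0.050 M (fed, over 80 min) |
| G | 1.2 equiv | 1.3 equiv | 2.3 equiv | 1.00 equiv | 2.00 equiv |
| remark | run made earlier | run made earlier | run made earlier |  |  |
| time |  |  |  | 5.0 h | 5.0 h |

| run | time / h | Q / % | L / % |
|---|---|---|---|
| grey | 0.250 | 17 | 0 |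
| grey | 0.500 | 34 | 4 |
| grey | 1.00 | 65 | 9 |
| grey | 2.00 | 73 | 21 |
| grey | 4.00 | 52 | 26 |
| teal | 0.250 | 15 | 3 |
| teal | 0.500 | 37 | 4 |
| teal | 1.00 | 63 | 13 |
| teal | 2.00 | 69 | 20 |
| teal | 4.00 | 49 | 25 |
| green | 0.333 | 23 | 1 |
| green | 0.833 | 50 | 12 |
| green | 1.50 | 70 | 24 |
| green | 2.50 | 52 | 34 |
| green | 4.00 | 37 | 37 |

(scatter of a reading: 1.5 percentage points)

- percentages count the whole charge, also what has not yet gone in

- part of the Q that has reacted at the end, midnight
- part of the Q that has reacted at the end, spring
- what raising the equivalents of G from its lowest to its highest value here does to the part of the Q that has reacted (changes below 5 percentage points count as none) (it rises / it falls / no change)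

A steady feed has a mean: the average portion of Q enters at mid-feed. So I replace the feed by one shot at that moment. At the asked time the charge then has a mean age:

age = 4.33 h

Let q be the fraction of the charge left as Q. Green at 4.00 h has q = 37% and a mean age of 3.33 h, which gives 0.298 /h. I call this κ, the mean loss constant: minus ln q over the mean age, an averaged pseudo-first-order constant. Grey at 4.00 h gives 0.196 /h. A straight line in equivalents through these two gives my κ for each flask:

midnight: κ = 0.178 /h, reacted = 53.7%

spring: κ = 0.270 /h, reacted = 69.0%

But a mean is not a constant. Green's κ was higher at 2.50 h, at 0.357 /h, so a flat κ reads high. If that fall runs on for one more hour, spring loses about 5.2 percentage points. The fall in grey takes about 4 points off midnight. My ranges are therefore 49.7% to 53.7% and 63.8% to 69.0%.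

The forecast gives 53% (47% to 59%) for midnight and 67% (61% to 73%) for spring, by “Interpolating at about 13 points per equivalent”. Its trend: it rises.

The flask gives 48.9% for midnight and 66.8% for spring: it rises, by 18 points. Midnight lands just under my low end.

    Q + G → Z + L (k = 6.70 /M/h)
    G + Z ⇌ X, settled at all times (K = 350 /M)
    Q + L → J (k = 5.50 /M/h)
    D ⇌ Z, rate k4*(cs4 - [Z]) while solid is left; crystals form when [Z] > cs4 (solubility = 7.80 mM, k = 6.30 /h)
    2 G → E (k = 2.50 /M/h)

The Q left in spring at the end gives a κ of 0.255 /h, below my flat value. This κ is read on Q, so it takes in whatever route Q leaves by. The neighbouring flask is spring left until 12 h, at a mean age of 11.3 h. Spring's κ held flat leaves q = 5.61%. The neighbouring flask leaves 13% of the Q, so 87.3% has reacted and its κ is 0.182 /h. In the neighbouring flask, J stands at 58.6% and L at 28.7%, with 6.7% of the charged G still there unbound.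

The earlier runs and the new flask come from a simulation with constants of no real substance; the scatter is artificial.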